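**Retrosynthetic overview**
- The target comes from C4 oxidation of an epoxy alcohol, made by hydroxyl-directed epoxidation of the C2=C3 ring olefin (the oxirane is the second ring, formed last), after Luche reduction and bis-angeloylation of a diol enone.
- The diol enone (carbocycle, first ring) comes from an asymmetric intramolecular carbonyl-ene closure of an open-chain 2-oxofarnesa-3,6,10-trienal: farnesane C1 (CHO) is attacked by the C6=C7 olefin, the C7 bisabolyl cation loses H-14, and C5, C6 and the 7(14)-olefin are set in one step.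
- The keto aldehyde comes from a (Z,Z)-skipped diene built in one pot by a double Wittig reaction of a C3 bis-phosphonium salt with two α-alkoxy methyl ketones.
- The two ketones come from sulcatone (organocatalytic α-oxygenation sets C8) and from methyl (R)-glycerate acetonide.

Assumption: ring compounds carry bisabolane numbering (ring C1–C6, CH3-15 on C3, side chain C7–C14 on C6; farnesane C1, C2, C3, C4, C5, C6 of the open-chain precursors become C5, C4, C3, C2, C1, C6), and the target is read as (2S,3S,5S,6S,8S) with the epoxide cis to the side chain and trans to the C5 angelate.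

**Step 1**
Reactants: 1 6-methylhept-5-en-2-one (sulcatone)
Product: 3 (S)-3-hydroxy-6-methylhept-5-en-2-one, via anilinooxy ketone 2 (not isolated)
Conditions: D-proline (20 mol%), PhNO (limiting, slow addition), 1 (3 equiv), DMF, 0 °C; then CuSO4·5H2O (30 mol%), MeOH, 0 °C
Reagents that add atoms: nitrosobenzene, O=Nc1ccccc1
Why: Proline-enamine α-aminoxylation (O-selective nitroso aldol) oxygenates the more substituted α-carbon of the methyl ketone, D-proline directing attack to the enamine face that gives 3S (L-proline gives R with ketones), and copper-catalysed N–O cleavage then frees the ketol without racemisation.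

**Step 2**
Reactants: 3 (S)-3-hydroxy-6-methylhept-5-en-2-one
Product: 4 (S)-3-(tert-butyldimethylsilyloxy)-6-methylhept-5-en-2-one
Conditions: TBSCl, imidazole, DMF, 0 → 23 °C
Reagents that add atoms: tert-butyldimethylsilyl chloride, CC(C)(C)[Si](C)(C)Cl
Why: Silyl ether formation under weakly basic conditions leaves the stereocentre untouched and installs the α-silyloxy group that later steers the Wittig geometry.

**Step 3**
Reactants: 5 methyl (R)-2,2-dimethyl-1,3-dioxolane-4-carboxylate
Product: 7 (R)-1-(2,2-dimethyl-1,3-dioxolan-4-yl)ethan-1-one, via Weinreb amide 6 (not isolated)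
Conditions: MeNH(OMe)·HCl (1.5 equiv), i-PrMgCl (3.0 equiv), THF, −20 °C; then MeMgBr (2 equiv), −20 → 0 °C
Reagents that add atoms: methylmagnesium bromide, C[Mg]Br; N,O-dimethylhydroxylamine hydrochloride, CNOC.Cl (its atoms stay in 6 only)
Why: One-pot Weinreb ketone synthesis, in which the chelated tetrahedral adduct of the N-methoxy-N-methylamide with MeMgBr stops at the methyl ketone; the dioxolane centre is retained (it is erased in step 6 in any case).

**Step 4**
Reactants: 8 propane-1,3-diylbis(triphenylphosphonium) dibromide; 4 (S)-3-(tert-butyldimethylsilyloxy)-6-methylhept-5-en-2-one; 7 (R)-1-(2,2-dimethyl-1,3-dioxolan-4-yl)ethan-1-one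
Product: 12 (4S)-4-[(2Z,5Z,7S)-7-(tert-butyldimethylsilyloxy)-6,10-dimethylundeca-2,5,9-trien-2-yl]-2,2-dimethyl-1,3-dioxolane, via mono-ylide 9 (not isolated), via phosphonium salt 10 (not isolated), via ylide 11 (not isolated)
Conditions: 8 (1.1 equiv), KN(SiMe3)2 (1.1 equiv), THF, −78 → 0 °C; 4 (1.0 equiv), −78 → 23 °C; KN(SiMe3)2 (1.1 equiv), −78 °C; 7 (1.5 equiv), −78 → 23 °C
Reagents that add atoms: none
Why: Two consecutive Wittig olefinations from one C3 bis-phosphonium linchpin, in which unstabilised ylides add to α-alkoxy methyl ketones so that the oxygenated carbon ends up cis to the ylide chain (Z-selective Wittig of α-alkoxy ketones), setting both Z olefins of the skipped diene, while salt-free conditions at −78 °C keep the α-silyloxy centre from epimerising.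

**Step 5**
Reactants: 12 (4S)-4-[(2Z,5Z,7S)-7-(tert-butyldimethylsilyloxy)-6,10-dimethylundeca-2,5,9-trien-2-yl]-2,2-dimethyl-1,3-dioxolane
Product: 13 (2S,3Z,6Z,8S)-8-(tert-butyldimethylsilyloxy)-3,7,11-trimethyldodeca-3,6,10-triene-1,2-diol
Conditions: PPTS (0.2 equiv), MeOH, 23 °C
Reagents that add atoms: none
Why: Acid-catalysed transacetalisation (acetonide methanolysis) frees the terminal allylic diol while the hindered secondary TBS ether survives PPTS; no stereocentre is touched.

**Step 6**
Reactants: 13 (2S,3Z,6Z,8S)-8-(tert-butyldimethylsilyloxy)-3,7,11-trimethyldodeca-3,6,10-triene-1,2-diol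
Product: 14 (3Z,6Z,8S)-8-(tert-butyldimethylsilyloxy)-3,7,11-trimethyl-2-oxododeca-3,6,10-trienal
Conditions: IBX (3 equiv), DMSO, 23 °C; filtered, dried azeotropically (toluene, 4 Å MS) and used at once
Reagents that add atoms: none
Why: IBX oxidises 1,2-diols to 1,2-dicarbonyls without C–C cleavage and under neutral conditions, so both alcohols reach the carbonyl level without isomerising the Z-enone or the doubly allylic CH2.

**Step 7**
Reactants: 14 (3Z,6Z,8S)-8-(tert-butyldimethylsilyloxy)-3,7,11-trimethyl-2-oxododeca-3,6,10-trienal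
Product: 16 (5S,6S,8S)-5,8-dihydroxybisabola-2,7(14),10-trien-4-one, via silyl ether 15 (not isolated)
Conditions: Cu(SbF6)2·[(S,S)-t-Bu-box] (10–20 mol%; box = 2,2'-(propane-2,2-diyl)bis[(4S)-4-tert-butyl-4,5-dihydro-1,3-oxazole]), 4 Å MS, CH2Cl2 (0.02 M), −40 → 0 °C; then HF·pyridine, THF, 0 → 23 °C
Reagents that add atoms: none
Why: Proposed new method: asymmetric intramolecular glyoxal-ene (cation–olefin, Prins-type) cyclisation, in which the α-keto aldehyde chelates the C2-symmetric copper Lewis acid in a square-planar complex whose tert-butyl groups leave only the si face of the aldehyde open, the 6Z olefin attacks farnesane C1 through a chair-like six-membered transition state with the side chain equatorial (C5–OH trans to C6, hence 5S,6S), and the methyl group trans to the tether gives its proton to the carbonyl oxygen as the C7 bisabolyl cation develops, which places the olefin at C7(14); the closest known reactions are copper–bisoxazoline glyoxylate-ene reactions (S carbinols with the S,S tert-butyl ligand), intramolecular ene cyclisations of unsaturated α-keto esters and the neral-to-isopiperitenol cyclisation, and HF·pyridine then removes the TBS group in the same flask.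

**Step 8**
Reactants: 16 (5S,6S,8S)-5,8-dihydroxybisabola-2,7(14),10-trien-4-one; 17 angelic acid [(Z)-2-methylbut-2-enoic acid]
Product: 18 (5S,6S,8S)-5,8-bis(angeloyloxy)bisabola-2,7(14),10-trien-4-one
Conditions: 17 (3 equiv), 2,4,6-Cl3C6H2COCl (3 equiv), Et3N (6 equiv), toluene, 23 °C; then 16, 80 °C (no DMAP)
Reagents that add atoms: none
Why: Yamaguchi esterification, in which the mixed anhydride of angelic acid acylates both secondary alcohols without a nucleophilic catalyst, conditions that keep the Z (angelate) geometry from isomerising to tiglate; no stereocentre is formed.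

**Step 9**
Reactants: 18 (5S,6S,8S)-5,8-bis(angeloyloxy)bisabola-2,7(14),10-trien-4-one
Product: 19 (4S,5S,6S,8S)-5,8-bis(angeloyloxy)bisabola-2,7(14),10-trien-4-ol
Conditions: NaBH4, CeCl3·7H2O, MeOH, −78 °C
Reagents that add atoms: none
Why: Luche 1,2-reduction, in which hydride adds axially to the C4 carbonyl to give the equatorial 4α-alcohol (4S, trans to the equatorial C5 ester and cis to the side chain), as carvone gives cis-carveol, while the angelate esters are not reduced.

**Step 10**
Reactants: 19 (4S,5S,6S,8S)-5,8-bis(angeloyloxy)bisabola-2,7(14),10-trien-4-ol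
Product: 20 (2S,3R,4R,5S,6S,8S)-5,8-bis(angeloyloxy)-2,3-epoxybisabola-7(14),10-dien-4-ol
Conditions: VO(acac)2 (5 mol%), t-BuOOH (1.5 equiv), CH2Cl2, 0 → 23 °C
Reagents that add atoms: tert-butyl hydroperoxide, CC(C)(C)OO
Why: Hydroxyl-directed epoxidation, in which the alkylperoxo vanadate bound to the allylic C4 alkoxide delivers oxygen to the same (α) face of the C2=C3 olefin, giving the epoxide cis to the side chain and trans to the C5 ester, and leaves the prenyl, exo-methylene and angelate olefins untouched.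

**Step 11**
Reactants: 20 (2S,3R,4R,5S,6S,8S)-5,8-bis(angeloyloxy)-2,3-epoxybisabola-7(14),10-dien-4-ol
Product: 21 (2S,3S,5S,6S,8S)-5,8-bis(angeloyloxy)-2,3-epoxybisabola-7(14),10-dien-4-one
Conditions: Dess–Martin periodinane, NaHCO3, CH2Cl2, 0 → 23 °C
Reagents that add atoms: none
Why: Dess–Martin oxidation turns the epoxy alcohol into the epoxy ketone under buffered conditions that do not epimerise the α-acyloxy centre C5 or open the epoxide; all five stereocentres are already in place (the C3 descriptor changes from R to S only through CIP priorities).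

**Compound list**
1 | 6-methylhept-5-en-2-one (sulcatone) | CC(=O)CCC=C(C)C | starting material
2 | (S)-6-methyl-3-[(phenylamino)oxy]hept-5-en-2-one | CC(=O)[C@@H](ONc1ccccc1)CC=C(C)C | intermediate
3 | (S)-3-hydroxy-6-methylhept-5-en-2-one | CC(=O)[C@@H](O)CC=C(C)C | intermediate
4 | (S)-3-(tert-butyldimethylsilyloxy)-6-methylhept-5-en-2-one | CC(=O)[C@@H](O[Si](C)(C)C(C)(C)C)CC=C(C)C | intermediate
5 | methyl (R)-2,2-dimethyl-1,3-dioxolane-4-carboxylate | COC(=O)[C@H]1COC(C)(C)O1 | starting material
6 | (R)-N-methoxy-N,2,2-trimethyl-1,3-dioxolane-4-carboxamide | CON(C)C(=O)[C@H]1COC(C)(C)O1 | intermediate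
7 | (R)-1-(2,2-dimethyl-1,3-dioxolan-4-yl)ethan-1-one | CC(=O)[C@H]1COC(C)(C)O1 | intermediate
8 | propane-1,3-diylbis(triphenylphosphonium) dibromide | [Br-].[Br-].c1ccc(cc1)[P+](CCC[P+](c1ccccc1)(c1ccccc1)c1ccccc1)(c1ccccc1)c1ccccc1 | starting material
9 | triphenyl[3-(triphenyl-λ5-phosphanylidene)propyl]phosphonium bromide (mono-ylide) | [Br-].c1ccc(cc1)P(=CCC[P+](c1ccccc1)(c1ccccc1)c1ccccc1)(c1ccccc1)c1ccccc1 | intermediate
10 | [(3Z,5S)-5-(tert-butyldimethylsilyloxy)-4,8-dimethylnona-3,7-dien-1-yl]triphenylphosphonium bromide | [Br-].CC(C)=CC[C@H](O[Si](C)(C)C(C)(C)C)/C(C)=C\CC[P+](c1ccccc1)(c1ccccc1)c1ccccc1 | intermediate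
11 | [(3Z,5S)-5-(tert-butyldimethylsilyloxy)-4,8-dimethylnona-3,7-dien-1-ylidene]triphenyl-λ5-phosphane (ylide) | CC(C)=CC[C@H](O[Si](C)(C)C(C)(C)C)/C(C)=C\CC=P(c1ccccc1)(c1ccccc1)c1ccccc1 | intermediate
12 | (4S)-4-[(2Z,5Z,7S)-7-(tert-butyldimethylsilyloxy)-6,10-dimethylundeca-2,5,9-trien-2-yl]-2,2-dimethyl-1,3-dioxolane | CC(C)=CC[C@H](O[Si](C)(C)C(C)(C)C)/C(C)=C\C/C=C(C)\[C@H]1COC(C)(C)O1 | intermediate
13 | (2S,3Z,6Z,8S)-8-(tert-butyldimethylsilyloxy)-3,7,11-trimethyldodeca-3,6,10-triene-1,2-diol | CC(C)=CC[C@H](O[Si](C)(C)C(C)(C)C)/C(C)=C\C/C=C(C)\[C@H](O)CO | intermediate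
14 | (3Z,6Z,8S)-8-(tert-butyldimethylsilyloxy)-3,7,11-trimethyl-2-oxododeca-3,6,10-trienal | CC(C)=CC[C@H](O[Si](C)(C)C(C)(C)C)/C(C)=C\C/C=C(C)\C(=O)C=O | intermediate
15 | (5S,6S,8S)-8-(tert-butyldimethylsilyloxy)-5-hydroxybisabola-2,7(14),10-trien-4-one | C=C([C@H](CC=C(C)C)O[Si](C)(C)C(C)(C)C)[C@@H]1CC=C(C)C(=O)[C@H]1O | intermediate
16 | (5S,6S,8S)-5,8-dihydroxybisabola-2,7(14),10-trien-4-one | C=C([C@H](CC=C(C)C)O)[C@@H]1CC=C(C)C(=O)[C@H]1O | intermediate
17 | angelic acid [(Z)-2-methylbut-2-enoic acid] | C/C=C(/C)C(=O)O | starting material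
18 | (5S,6S,8S)-5,8-bis(angeloyloxy)bisabola-2,7(14),10-trien-4-one | C=C([C@H](CC=C(C)C)OC(=O)/C(C)=C\C)[C@@H]1CC=C(C)C(=O)[C@H]1OC(=O)/C(C)=C\C | intermediate
19 | (4S,5S,6S,8S)-5,8-bis(angeloyloxy)bisabola-2,7(14),10-trien-4-ol | C=C([C@H](CC=C(C)C)OC(=O)/C(C)=C\C)[C@@H]1CC=C(C)[C@H](O)[C@H]1OC(=O)/C(C)=C\C | intermediate
20 | (2S,3R,4R,5S,6S,8S)-5,8-bis(angeloyloxy)-2,3-epoxybisabola-7(14),10-dien-4-ol | C=C([C@H](CC=C(C)C)OC(=O)/C(C)=C\C)[C@@H]1C[C@@H]2O[C@]2(C)[C@H](O)[C@H]1OC(=O)/C(C)=C\C | intermediate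
21 | (2S,3S,5S,6S,8S)-5,8-bis(angeloyloxy)-2,3-epoxybisabola-7(14),10-dien-4-one (CNP0271744.2) | C=C([C@H](CC=C(C)C)OC(=O)/C(C)=C\C)[C@@H]1C[C@@H]2O[C@]2(C)C(=O)[C@H]1OC(=O)/C(C)=C\C | target

**Step count and risks**
Total steps: 11. Longest linear sequence: 10 (steps 1, 2, 4, 5, 6, 7, 8, 9, 10, 11 from sulcatone).

The three steps most likely to fail:

Step 7 (key closure). The glyoxal may cyclise without the catalyst and give ring diastereomers. Its hydrate may block the copper centre. The ligand may be mismatched with the C8 centre, or induce the opposite sense (the R,R ligand would then be tried first).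

Step 4 (one-pot double Wittig). The mono-ylide may not form cleanly from the sparingly soluble bis-salt, giving symmetrical dienes. Ketone 4 may be enolised by the ylide, which erodes C8. The Z selectivity may be lower with the cationic ylide. The fallback builds the linchpin stepwise, sets out from 4 and comes back at 12. Ketone 4 is olefinated with the oxido-ylide from (3-hydroxypropyl)triphenylphosphonium bromide (2 equiv KN(SiMe3)2, THF, −78 → 23 °C) to (3Z,5S)-5-(tert-butyldimethylsilyloxy)-4,8-dimethylnona-3,7-dien-1-ol F1, which is purified at this stage to remove any E isomer. I2, PPh3 and imidazole (CH2Cl2, 0 °C) give (3Z,5S)-5-(tert-butyldimethylsilyloxy)-1-iodo-4,8-dimethylnona-3,7-diene F2. PPh3 (MeCN, 60 °C) gives [(3Z,5S)-5-(tert-butyldimethylsilyloxy)-4,8-dimethylnona-3,7-dien-1-yl]triphenylphosphonium iodide F3. KN(SiMe3)2 followed by ketone 7 (THF, −78 → 23 °C) then gives 12.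

Step 6 (keto aldehyde). The Z-enone glyoxal can hydrate, oligomerise or shift its doubly allylic CH2 into conjugation during a one-step double oxidation. The fallback oxidises the two carbinols separately, sets out from 13 and comes back at 14. MnO2 (CH2Cl2, 23 °C) oxidises only the allylic secondary alcohol to (3Z,6Z,8S)-8-(tert-butyldimethylsilyloxy)-1-hydroxy-3,7,11-trimethyldodeca-3,6,10-trien-2-one F4. The classical ketol-to-glyoxal oxidation with Cu(OAc)2 (cat., air, MeOH, 23 °C) then gives 14, freed from its methanol hemiacetal by azeotropic drying before step 7.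

**Further compounds**
F1 | step 4 | (3Z,5S)-5-(tert-butyldimethylsilyloxy)-4,8-dimethylnona-3,7-dien-1-ol | CC(C)=CC[C@H](O[Si](C)(C)C(C)(C)C)/C(C)=C\CCO
F2 | step 4 | (3Z,5S)-5-(tert-butyldimethylsilyloxy)-1-iodo-4,8-dimethylnona-3,7-diene | CC(C)=CC[C@H](O[Si](C)(C)C(C)(C)C)/C(C)=C\CCI
F3 | step 4 | [(3Z,5S)-5-(tert-butyldimethylsilyloxy)-4,8-dimethylnona-3,7-dien-1-yl]triphenylphosphonium iodide | [I-].CC(C)=CC[C@H](O[Si](C)(C)C(C)(C)C)/C(C)=C\CC[P+](c1ccccc1)(c1ccccc1)c1ccccc1
F4 | step 6 | (3Z,6Z,8S)-8-(tert-butyldimethylsilyloxy)-1-hydroxy-3,7,11-trimethyldodeca-3,6,10-trien-2-one | CC(C)=CC[C@H](O[Si](C)(C)C(C)(C)C)/C(C)=C\C/C=C(C)\C(=O)CO
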